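**Retrosynthetic overview**

- The target is the (2S,3S,2′S,3′S)-trans,trans compound with an E-stilbene. Its four stereocentres are C2/C3 of the dihydrofuran ring of unit A (styryl at C6) and C2′/C3′ of the dihydrofuran ring of unit B (bonded through C6′ to C3, 3,5-dihydroxyphenyl at C3′). Each ring is a flat 3-aryl-4-oxybenzofuran plus a 4-hydroxyphenyl group at C2 and a hydrogen at C3.
- Endgame: the stilbene C=C comes from the C6 aldehyde by Horner–Wadsworth–Emmons olefination, and the seven O-methyl groups are removed last.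
- Key disconnection: both C2–aryl bonds and both C3–H bonds are made in one twofold enantioselective reductive Heck dearomatisation of the achiral bis(3-arylbenzofuran) aldehyde with 4-iodoanisole.
- The bis(benzofuran) aldehyde is built from 3,5-dimethoxybenzaldehyde used three times. Two successive lithiations between methoxy groups, each followed by addition to the aldehyde, give a triaryl diol. Twofold oxidation, twofold methoxymethylenation and one HBr-induced twofold demethylative cyclodehydration then close the furan rings of units A and B in the same operation (step 6); no ring is formed afterwards.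

Key step: step 7

Assumption: the sense of induction of the chiral ligand cannot be predicted reliably; a first run settles which BINAP enantiomer gives the 2S,3S,2′S,3′S series.

**Route**

Step 1
Reactants: 1 3,5-dimethoxybenzaldehyde
Product: 2 acetal 1-(dimethoxymethyl)-3,5-dimethoxybenzene
Conditions: HC(OMe)3, TsOH·H2O (cat.), MeOH, rt; then Et3N
Reagents that add atoms: trimethyl orthoformate COC(OC)OC; methanol CO
Why: Acid-catalysed acetalisation, driven to completion by the orthoformate as water scavenger, masks the aldehyde in a form that survives organolithium and ylide chemistry and is released again in the acid step 6.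

Step 2
Reactants: 2 acetal 1-(dimethoxymethyl)-3,5-dimethoxybenzene; 1 3,5-dimethoxybenzaldehyde
Product: 4 carbinol [4-(dimethoxymethyl)-2,6-dimethoxyphenyl](3,5-dimethoxyphenyl)methanol (racemic), via aryllithium 3 (not isolated)
Conditions: n-BuLi (slight deficit to 2), THF, 0 °C → rt; then 1, −78 °C → rt; H2O
Reagents that add atoms: none
Why: Directed ortho-metalation removes the ring proton flanked by both methoxy groups (C4 of the acetal, as with other 5-substituted 1,3-dimethoxybenzenes) and the aryllithium adds 1,2 to the aldehyde; the acetal ring becomes ring A, the new 3,5-dimethoxyphenyl ring becomes ring B, and the racemic carbinol centre is erased in step 4.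

Step 3
Reactants: 4 carbinol [4-(dimethoxymethyl)-2,6-dimethoxyphenyl](3,5-dimethoxyphenyl)methanol; 1 3,5-dimethoxybenzaldehyde
Product: 6 diol [4-(dimethoxymethyl)-2,6-dimethoxyphenyl]{4-[(3,5-dimethoxyphenyl)(hydroxy)methyl]-3,5-dimethoxyphenyl}methanol (mixture of racemic diastereomers), via dilithio species 5 (not isolated)
Conditions: n-BuLi (2.05 equiv), THF, 0 °C → rt; then 1 (1.1 equiv), −78 °C → rt; H2O
Reagents that add atoms: none
Why: The first equivalent of n-BuLi forms the lithium alkoxide, which protects the benzhydrylic C–H, and the second performs the same directed ortho-metalation as in step 2 at the ring B proton flanked by two methoxy groups (the positions next to the carbinol carbon are activated by one methoxy group only and are shielded by the diarylmethyl group), after which the aryllithium adds 1,2 to the aldehyde; both carbinol centres are erased in step 4.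

Step 4
Reactants: 6 diol [4-(dimethoxymethyl)-2,6-dimethoxyphenyl]{4-[(3,5-dimethoxyphenyl)(hydroxy)methyl]-3,5-dimethoxyphenyl}methanol
Product: 9 diketone [4-(dimethoxymethyl)-2,6-dimethoxyphenyl][4-(3,5-dimethoxybenzoyl)-3,5-dimethoxyphenyl]methanone, via B–C keto alcohol 7 (not isolated), via A–B keto alcohol 8 (not isolated)
Conditions: activated MnO2 (large excess), CH2Cl2, rt
Reagents that add atoms: none
Why: MnO2 oxidation of doubly benzylic alcohols converts both carbinols into diaryl ketones under neutral conditions that leave the dimethyl acetal intact.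

Step 5
Reactants: 9 diketone [4-(dimethoxymethyl)-2,6-dimethoxyphenyl][4-(3,5-dimethoxybenzoyl)-3,5-dimethoxyphenyl]methanone; 10 (methoxymethyl)triphenylphosphonium chloride
Product: 14 bis(enol ether) 5-{1-[4-(dimethoxymethyl)-2,6-dimethoxyphenyl]-2-methoxyethenyl}-2-[1-(3,5-dimethoxyphenyl)-2-methoxyethenyl]-1,3-dimethoxybenzene (mixture of E/Z isomers), via ylide 11 (not isolated), via B–C enol ether ketone 12 (not isolated), via A–B enol ether ketone 13 (not isolated)
Conditions: 10 (6 equiv), KOtBu (5.8 equiv), THF, 0 °C; then 9, 0 → 60 °C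
Reagents that add atoms: none
Why: Wittig methoxymethylenation of the two non-enolisable diaryl ketones with an excess of the unstabilised ylide should give the doubly one-carbon-homologated enol ether; the E/Z ratio at either double bond is irrelevant because all isomers converge in step 6.

Step 6
Reactants: 14 bis(enol ether) 5-{1-[4-(dimethoxymethyl)-2,6-dimethoxyphenyl]-2-methoxyethenyl}-2-[1-(3,5-dimethoxyphenyl)-2-methoxyethenyl]-1,3-dimethoxybenzene
Product: 18 bis(benzofuran) aldehyde 3-[3-(3,5-dimethoxyphenyl)-4-methoxy-1-benzofuran-6-yl]-4-methoxy-1-benzofuran-6-carbaldehyde, via trialdehyde 15 (not isolated), via unit B benzofuran dialdehyde 16 (not isolated), via unit A benzofuran dialdehyde 17 (not isolated)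
Conditions: 48% aq. HBr, AcOH, 55 °C (dilute)
Reagents that add atoms: water O
Why: Acid hydrolysis of both enol ethers and of the acetal gives trialdehyde 15, in each 2,2-diarylacetaldehyde unit the protonated formyl group is attacked by the oxygen of a neighbouring ortho-methoxy group to form a five-membered oxonium ion, bromide removes the methyl group by SN2 and the lactol dehydrates to the aromatic furan (demethylative cyclodehydration of ortho-methoxyaryl carbonyl compounds), so only the two participating methyl ethers are cleaved at a temperature where ordinary aryl methyl ethers resist HBr, and because each formyl group has ortho-methoxy groups on one of its two aryl rings only (ring B for the terminal unit, ring A for the internal unit) the regiochemistry of both closures is fixed.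

Step 7
Reactants: 18 bis(benzofuran) aldehyde 3-[3-(3,5-dimethoxyphenyl)-4-methoxy-1-benzofuran-6-yl]-4-methoxy-1-benzofuran-6-carbaldehyde; 19 4-iodoanisole
Product: 22 (2S,3S)-3-[(2S,3S)-3-(3,5-dimethoxyphenyl)-4-methoxy-2-(4-methoxyphenyl)-2,3-dihydro-1-benzofuran-6-yl]-4-methoxy-2-(4-methoxyphenyl)-2,3-dihydro-1-benzofuran-6-carbaldehyde, via B-unit mono-adduct 20 (not isolated), via A-unit mono-adduct 21 (not isolated)
Conditions: 19 (4 equiv), Pd(OAc)2 (10 mol%), BINAP (12 mol%, its enantiomer chosen to give 22), HCO2Na (5 equiv, added in portions), DMF–MeOH 4:1, 90 °C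
Reagents that add atoms: none
Why: Proposed new method: 4-iodoanisole adds oxidatively to the zerovalent palladium–bisphosphine complex and the aryl–palladium species adds syn across C2=C3 of each 3-arylbenzofuran, aryl to the oxygen-bearing C2 and palladium to C3, where the C3 aryl group holds it as a π-benzyl complex; iodide/formate exchange, loss of CO2 and C–H reductive elimination with retention then put hydrogen at C3 on the face of the new C2 aryl group, which leaves the two aryl groups trans. The closest known reaction type is the palladium-catalysed enantioselective dearomative reductive Heck reaction of indoles and benzofurans with tethered aryl halides and formate, whereas an intermolecular, twofold version on 3-arylbenzofurans is not established. No ring is closed; two C–C and two C–H bonds are formed. C2 and C2′ are set by the chiral ligand through the furan face chosen in the migratory insertion, and C3 and C3′ follow from them through syn addition and retentive reduction; the two furans are remote, so each is under catalyst control and the homochiral (2S,3S,2′S,3′S) isomer should dominate, with minor-face events diverted into separable heterochiral diastereomers. The step needs C2 regioselectivity, which the enol-ether polarisation and the benzylic stabilisation of palladium at C3 provide, and it needs reduction to outrun C2–H arylation and ring opening, which is secured because the C3–palladium intermediate has no syn β-hydrogen (C3 carries none, the C2–H is anti) and the ring C2–O bond cannot become syn-coplanar with palladium. Premature formate reduction of the aryl–palladium species is countered by the excess of 19 and the portionwise addition of formate.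

Step 8
Reactants: 22 (2S,3S)-3-[(2S,3S)-3-(3,5-dimethoxyphenyl)-4-methoxy-2-(4-methoxyphenyl)-2,3-dihydro-1-benzofuran-6-yl]-4-methoxy-2-(4-methoxyphenyl)-2,3-dihydro-1-benzofuran-6-carbaldehyde; 23 diethyl (4-methoxybenzyl)phosphonate
Product: 25 heptamethyl ether (2S,3S)-3-[(2S,3S)-3-(3,5-dimethoxyphenyl)-4-methoxy-2-(4-methoxyphenyl)-2,3-dihydro-1-benzofuran-6-yl]-4-methoxy-2-(4-methoxyphenyl)-6-[(E)-2-(4-methoxyphenyl)ethenyl]-2,3-dihydro-1-benzofuran, via phosphonate anion 24 (not isolated)
Conditions: 23 (1.5 equiv), KOtBu (1.4 equiv), THF, 0 °C; then 22, −40 °C → rt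
Reagents that add atoms: none
Why: Horner–Wadsworth–Emmons olefination with a benzylic phosphonate anion should give the E-stilbene, and pre-forming the anion with less base than phosphonate and adding the aldehyde cold avoids deprotonation at the doubly benzylic C3 and C3′, so the four stereocentres stay untouched.

Step 9
Reactants: 25 heptamethyl ether (2S,3S)-3-[(2S,3S)-3-(3,5-dimethoxyphenyl)-4-methoxy-2-(4-methoxyphenyl)-2,3-dihydro-1-benzofuran-6-yl]-4-methoxy-2-(4-methoxyphenyl)-6-[(E)-2-(4-methoxyphenyl)ethenyl]-2,3-dihydro-1-benzofuran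
Product: 26 target (2S,3S)-3-[(2S,3S)-3-(3,5-dihydroxyphenyl)-4-hydroxy-2-(4-hydroxyphenyl)-2,3-dihydro-1-benzofuran-6-yl]-2-(4-hydroxyphenyl)-6-[(E)-2-(4-hydroxyphenyl)ethenyl]-2,3-dihydro-1-benzofuran-4-ol
Conditions: BBr3 (20 equiv), CH2Cl2, −78 °C → rt; then MeOH, H2O
Reagents that add atoms: none
Why: Exhaustive Lewis-acid demethylation of aryl methyl ethers with BBr3 (aryl borate formation with loss of bromomethane, hydrolysis on work-up) is the usual last step for permethylated oligostilbenes, and any reversible opening of a C2–O bond should reclose to the more stable trans isomer because C3 and C3′ are not epimerised by acid.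

**Compound list**

1 | 3,5-dimethoxybenzaldehyde | COc1cc(C=O)cc(OC)c1 | starting material
2 | 1-(dimethoxymethyl)-3,5-dimethoxybenzene | COC(OC)c1cc(OC)cc(OC)c1 | intermediate
3 | [4-(dimethoxymethyl)-2,6-dimethoxyphenyl]lithium (formed in the flask, not isolated) | [Li]c1c(OC)cc(C(OC)OC)cc1OC | intermediate
4 | [4-(dimethoxymethyl)-2,6-dimethoxyphenyl](3,5-dimethoxyphenyl)methanol (racemic) | OC(c1cc(OC)cc(OC)c1)c1c(OC)cc(C(OC)OC)cc1OC | intermediate
5 | lithium [4-(dimethoxymethyl)-2,6-dimethoxyphenyl](4-lithio-3,5-dimethoxyphenyl)methanolate (formed in the flask, not isolated) | [Li]OC(c1cc(OC)c([Li])c(OC)c1)c1c(OC)cc(C(OC)OC)cc1OC | intermediate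
6 | [4-(dimethoxymethyl)-2,6-dimethoxyphenyl]{4-[(3,5-dimethoxyphenyl)(hydroxy)methyl]-3,5-dimethoxyphenyl}methanol (mixture of racemic diastereomers) | OC(c1cc(OC)cc(OC)c1)c1c(OC)cc(C(O)c2c(OC)cc(C(OC)OC)cc2OC)cc1OC | intermediate
7 | {4-[[4-(dimethoxymethyl)-2,6-dimethoxyphenyl](hydroxy)methyl]-2,6-dimethoxyphenyl}(3,5-dimethoxyphenyl)methanone (racemic; formed in the flask, not isolated) | O=C(c1cc(OC)cc(OC)c1)c1c(OC)cc(C(O)c2c(OC)cc(C(OC)OC)cc2OC)cc1OC | intermediate
8 | [4-(dimethoxymethyl)-2,6-dimethoxyphenyl]{4-[(3,5-dimethoxyphenyl)(hydroxy)methyl]-3,5-dimethoxyphenyl}methanone (racemic; formed in the flask, not isolated) | OC(c1cc(OC)cc(OC)c1)c1c(OC)cc(C(=O)c2c(OC)cc(C(OC)OC)cc2OC)cc1OC | intermediate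
9 | [4-(dimethoxymethyl)-2,6-dimethoxyphenyl][4-(3,5-dimethoxybenzoyl)-3,5-dimethoxyphenyl]methanone | O=C(c1cc(OC)cc(OC)c1)c1c(OC)cc(C(=O)c2c(OC)cc(C(OC)OC)cc2OC)cc1OC | intermediate
10 | (methoxymethyl)triphenylphosphonium chloride | COC[P+](c1ccccc1)(c1ccccc1)c1ccccc1.[Cl-] | starting material
11 | (methoxymethylidene)triphenylphosphorane (formed in the flask, not isolated) | COC=P(c1ccccc1)(c1ccccc1)c1ccccc1 | intermediate
12 | [4-(dimethoxymethyl)-2,6-dimethoxyphenyl]{4-[1-(3,5-dimethoxyphenyl)-2-methoxyethenyl]-3,5-dimethoxyphenyl}methanone (E/Z mixture; formed in the flask, not isolated) | COC=C(c1cc(OC)cc(OC)c1)c1c(OC)cc(C(=O)c2c(OC)cc(C(OC)OC)cc2OC)cc1OC | intermediate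
13 | (4-{1-[4-(dimethoxymethyl)-2,6-dimethoxyphenyl]-2-methoxyethenyl}-2,6-dimethoxyphenyl)(3,5-dimethoxyphenyl)methanone (E/Z mixture; formed in the flask, not isolated) | O=C(c1cc(OC)cc(OC)c1)c1c(OC)cc(C(=COC)c2c(OC)cc(C(OC)OC)cc2OC)cc1OC | intermediate
14 | 5-{1-[4-(dimethoxymethyl)-2,6-dimethoxyphenyl]-2-methoxyethenyl}-2-[1-(3,5-dimethoxyphenyl)-2-methoxyethenyl]-1,3-dimethoxybenzene (mixture of E/Z isomers) | COC=C(c1cc(OC)cc(OC)c1)c1c(OC)cc(C(=COC)c2c(OC)cc(C(OC)OC)cc2OC)cc1OC | intermediate
15 | 2-{4-[1-(3,5-dimethoxyphenyl)-2-oxoethyl]-3,5-dimethoxyphenyl}-2-(4-formyl-2,6-dimethoxyphenyl)acetaldehyde (mixture of diastereomers; formed in the flask, not isolated) | O=CC(c1cc(OC)cc(OC)c1)c1c(OC)cc(C(C=O)c2c(OC)cc(C=O)cc2OC)cc1OC | intermediate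
16 | 2-[3-(3,5-dimethoxyphenyl)-4-methoxy-1-benzofuran-6-yl]-2-(4-formyl-2,6-dimethoxyphenyl)acetaldehyde (racemic; formed in the flask, not isolated) | O=CC(c1cc(OC)c2c(c1)occ2-c1cc(OC)cc(OC)c1)c1c(OC)cc(C=O)cc1OC | intermediate
17 | 3-{4-[1-(3,5-dimethoxyphenyl)-2-oxoethyl]-3,5-dimethoxyphenyl}-4-methoxy-1-benzofuran-6-carbaldehyde (racemic; formed in the flask, not isolated) | O=Cc1cc(OC)c2c(c1)occ2-c1cc(OC)c(C(C=O)c2cc(OC)cc(OC)c2)c(OC)c1 | intermediate
18 | 3-[3-(3,5-dimethoxyphenyl)-4-methoxy-1-benzofuran-6-yl]-4-methoxy-1-benzofuran-6-carbaldehyde | O=Cc1cc(OC)c2c(c1)occ2-c1cc(OC)c2c(c1)occ2-c1cc(OC)cc(OC)c1 | intermediate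
19 | 4-iodoanisole | COc1ccc(I)cc1 | starting material
20 | 3-[(2S,3S)-3-(3,5-dimethoxyphenyl)-4-methoxy-2-(4-methoxyphenyl)-2,3-dihydro-1-benzofuran-6-yl]-4-methoxy-1-benzofuran-6-carbaldehyde (formed in the flask, not isolated) | O=Cc1cc(OC)c2c(c1)occ2-c1cc(OC)c2c(c1)O[C@H](c1ccc(OC)cc1)[C@H]2c1cc(OC)cc(OC)c1 | intermediate
21 | (2S,3S)-3-[3-(3,5-dimethoxyphenyl)-4-methoxy-1-benzofuran-6-yl]-4-methoxy-2-(4-methoxyphenyl)-2,3-dihydro-1-benzofuran-6-carbaldehyde (formed in the flask, not isolated) | O=Cc1cc(OC)c2c(c1)O[C@H](c1ccc(OC)cc1)[C@H]2c1cc(OC)c2c(c1)occ2-c1cc(OC)cc(OC)c1 | intermediate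
22 | (2S,3S)-3-[(2S,3S)-3-(3,5-dimethoxyphenyl)-4-methoxy-2-(4-methoxyphenyl)-2,3-dihydro-1-benzofuran-6-yl]-4-methoxy-2-(4-methoxyphenyl)-2,3-dihydro-1-benzofuran-6-carbaldehyde | O=Cc1cc(OC)c2c(c1)O[C@H](c1ccc(OC)cc1)[C@H]2c1cc(OC)c2c(c1)O[C@H](c1ccc(OC)cc1)[C@H]2c1cc(OC)cc(OC)c1 | intermediate
23 | diethyl (4-methoxybenzyl)phosphonate | CCOP(=O)(Cc1ccc(OC)cc1)OCC | starting material
24 | potassium salt of the carbanion of diethyl (4-methoxybenzyl)phosphonate (formed in the flask, not isolated) | CCOP(=O)([CH-]c1ccc(OC)cc1)OCC.[K+] | intermediate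
25 | (2S,3S)-3-[(2S,3S)-3-(3,5-dimethoxyphenyl)-4-methoxy-2-(4-methoxyphenyl)-2,3-dihydro-1-benzofuran-6-yl]-4-methoxy-2-(4-methoxyphenyl)-6-[(E)-2-(4-methoxyphenyl)ethenyl]-2,3-dihydro-1-benzofuran | COc1ccc(/C=C/c2cc(OC)c3c(c2)O[C@H](c2ccc(OC)cc2)[C@H]3c2cc(OC)c3c(c2)O[C@H](c2ccc(OC)cc2)[C@H]3c2cc(OC)cc(OC)c2)cc1 | intermediate
26 | (2S,3S)-3-[(2S,3S)-3-(3,5-dihydroxyphenyl)-4-hydroxy-2-(4-hydroxyphenyl)-2,3-dihydro-1-benzofuran-6-yl]-2-(4-hydroxyphenyl)-6-[(E)-2-(4-hydroxyphenyl)ethenyl]-2,3-dihydro-1-benzofuran-4-ol | Oc1ccc(/C=C/c2cc(O)c3c(c2)O[C@H](c2ccc(O)cc2)[C@H]3c2cc(O)c3c(c2)O[C@H](c2ccc(O)cc2)[C@H]3c2cc(O)cc(O)c2)cc1 | target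

**Step count and risks**

Total step count: 9. Longest linear sequence: 9 steps (1 → 26).

Steps most likely to fail:

1. Step 7 (twofold dearomative reductive Heck). Formate may reduce the aryl–palladium species before it inserts into the trisubstituted aromatic C2=C3 bond, the reaction may divert to C2–H arylation, or facial selectivity may be insufficient. The fallback sets out from 18 and comes back at 22, using known chemistry and replacing catalyst control by resolution. Both C2–H bonds of 18 are arylated with 4-bromoanisole (Pd(OAc)2, PCy3·HBF4, PivOH, K2CO3, DMA, 110 °C; direct C2-arylation of 3-arylbenzofurans) to give the bis(2,3-diarylbenzofuran) aldehyde F1. The aldehyde is masked (HC(OMe)3, TsOH, MeOH) as the dimethyl acetal F2. Forcing heterogeneous hydrogenation (H2, 50 bar, Pd/C, EtOAc–MeOH, 60 °C) saturates each furan C2=C3 bond from one face to give the cis,cis tetrahydro acetal F3 as a mixture of racemic diastereomers. TFA in wet CH2Cl2 then ionises each C2–O bond reversibly through the 4-methoxybenzylic cation, which recloses to the more stable trans isomer, and hydrolyses the acetal. Preparative HPLC on a chiral stationary phase separates the stereoisomers of the trans,trans aldehyde to give 22.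

2. Step 6 (twofold demethylative cyclodehydration). Intermolecular Friedel–Crafts condensation of the electron-rich arenes with the three formyl groups, or unselective ether cleavage, may compete with ring closure. The fallback sets out from 9 and comes back at 18; it separates the demethylation from the ring closure and needs neither the Wittig reaction nor HBr. BCl3 (CH2Cl2, −78 → 0 °C; aqueous work-up) cleaves one methyl ether next to each ketone through the boron chelate and hydrolyses the acetal, giving the bis(ortho-hydroxy ketone) aldehyde F4. HC(OMe)3 and TsOH in MeOH restore the dimethyl acetal F5; the hydrogen-bonded diaryl ketones are not acetalised. Dimethylsulfoxonium methylide (Me3S(O)I, NaH, DMSO, rt → 50 °C; Corey–Chaykovsky reaction of ortho-hydroxyaryl ketones) converts each ketone into an oxirane that the neighbouring phenoxide opens at CH2, giving the bis(2,3-dihydrobenzofuran-3-ol) F6. TsOH in wet acetone at 50 °C dehydrates both tertiary benzylic alcohols to the furans and hydrolyses the acetal to give 18.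

3. Step 9 (global demethylation). The electron-rich stilbene may suffer hydrobromination, E/Z isomerisation or cationic oligomerisation during the long exposure to BBr3 and HBr. The fallback sets out from 22 and comes back at 26; it moves the demethylation ahead of the olefination and changes the protecting group. Aldehyde 22 is demethylated with BBr3 (CH2Cl2, −78 °C → rt) to the hexaphenol aldehyde F7. TBSCl and imidazole in DMF give the hexakis(tert-butyldimethylsilyl) ether aldehyde F8. Horner–Wadsworth–Emmons olefination with diethyl {4-[(tert-butyldimethylsilyl)oxy]benzyl}phosphonate (NaH, THF, 0 °C) gives the heptakis(tert-butyldimethylsilyl) ether of the target F9. Et3N·3HF in THF removes the silyl groups under near-neutral conditions to give 26.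

**Further compounds**

F1 | step 7 | 3-[3-(3,5-dimethoxyphenyl)-4-methoxy-2-(4-methoxyphenyl)-1-benzofuran-6-yl]-4-methoxy-2-(4-methoxyphenyl)-1-benzofuran-6-carbaldehyde | O=Cc1cc(OC)c2c(c1)oc(-c1ccc(OC)cc1)c2-c1cc(OC)c2c(c1)oc(-c1ccc(OC)cc1)c2-c1cc(OC)cc(OC)c1
F2 | step 7 | dimethyl acetal of F1, 6-(dimethoxymethyl)-3-[3-(3,5-dimethoxyphenyl)-4-methoxy-2-(4-methoxyphenyl)-1-benzofuran-6-yl]-4-methoxy-2-(4-methoxyphenyl)-1-benzofuran | COC(OC)c1cc(OC)c2c(c1)oc(-c1ccc(OC)cc1)c2-c1cc(OC)c2c(c1)oc(-c1ccc(OC)cc1)c2-c1cc(OC)cc(OC)c1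
F3 | step 7 | cis,cis 2,3,2′,3′-tetrahydro dimethyl acetal (mixture of racemic diastereomers; the (2R,3S,2′R,3′S) isomer that leads to 22 is drawn) | COC(OC)c1cc(OC)c2c(c1)O[C@@H](c1ccc(OC)cc1)[C@H]2c1cc(OC)c2c(c1)O[C@@H](c1ccc(OC)cc1)[C@H]2c1cc(OC)cc(OC)c1
F4 | step 6 | 4-[4-(3,5-dimethoxybenzoyl)-3-hydroxy-5-methoxybenzoyl]-3-hydroxy-5-methoxybenzaldehyde | O=C(c1cc(OC)cc(OC)c1)c1c(O)cc(C(=O)c2c(O)cc(C=O)cc2OC)cc1OC
F5 | step 6 | dimethyl acetal of F4, [4-(dimethoxymethyl)-2-hydroxy-6-methoxyphenyl][4-(3,5-dimethoxybenzoyl)-3-hydroxy-5-methoxyphenyl]methanone | O=C(c1cc(OC)cc(OC)c1)c1c(O)cc(C(=O)c2c(O)cc(C(OC)OC)cc2OC)cc1OC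
F6 | step 6 | 6-(dimethoxymethyl)-3-[3-(3,5-dimethoxyphenyl)-3-hydroxy-4-methoxy-2,3-dihydro-1-benzofuran-6-yl]-4-methoxy-2,3-dihydro-1-benzofuran-3-ol (mixture of racemic diastereomers) | COC(OC)c1cc(OC)c2c(c1)OCC2(O)c1cc(OC)c2c(c1)OCC2(O)c1cc(OC)cc(OC)c1
F7 | step 9 | (2S,3S)-3-[(2S,3S)-3-(3,5-dihydroxyphenyl)-4-hydroxy-2-(4-hydroxyphenyl)-2,3-dihydro-1-benzofuran-6-yl]-4-hydroxy-2-(4-hydroxyphenyl)-2,3-dihydro-1-benzofuran-6-carbaldehyde | O=Cc1cc(O)c2c(c1)O[C@H](c1ccc(O)cc1)[C@H]2c1cc(O)c2c(c1)O[C@H](c1ccc(O)cc1)[C@H]2c1cc(O)cc(O)c1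
F8 | step 9 | hexakis(tert-butyldimethylsilyl) ether of F7 | O=Cc1cc(O[Si](C)(C)C(C)(C)C)c2c(c1)O[C@H](c1ccc(O[Si](C)(C)C(C)(C)C)cc1)[C@H]2c1cc(O[Si](C)(C)C(C)(C)C)c2c(c1)O[C@H](c1ccc(O[Si](C)(C)C(C)(C)C)cc1)[C@H]2c1cc(O[Si](C)(C)C(C)(C)C)cc(O[Si](C)(C)C(C)(C)C)c1
F9 | step 9 | heptakis(tert-butyldimethylsilyl) ether of 26 | CC(C)(C)[Si](C)(C)Oc1ccc(/C=C/c2cc(O[Si](C)(C)C(C)(C)C)c3c(c2)O[C@H](c2ccc(O[Si](C)(C)C(C)(C)C)cc2)[C@H]3c2cc(O[Si](C)(C)C(C)(C)C)c3c(c2)O[C@H](c2ccc(O[Si](C)(C)C(C)(C)C)cc2)[C@H]3c2cc(O[Si](C)(C)C(C)(C)C)cc(O[Si](C)(C)C(C)(C)C)c2)cc1
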